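## Structural features

The target (37) is a seco-meroterpenoid. A cyclohexane (ring B, C1–C6) is trans-fused through C4 and C5 to a cyclohexene (ring C: C4, C5, C7, C8=C9, C10; methyl on C9). Ring B carries a δ-lactone spiro-linked at C6 (C6–C12–C13–C14(=O)–O–C15–C6) and an isopropenyl group (C16) at C1. C10 is the spiro atom of a 3-hydroxy-2,3-dihydrofuro[3,2-c]pyran-4-one: the ring oxygen joins C10 to C4', the carbinol C11 joins C10 to C3', and C6' bears a pyridin-3-yl group.

Five stereocentres are contiguous (C10, C4, C5, C6, C1) and a sixth, C11, sits next to C10; C4, C6 and C10 are fully substituted. Taking the face of ring B that carries the C4 methyl group as β, C15 (axial), the C7 chain and the isopropenyl group (both equatorial) are β, whereas C10 and C12 are α. At C10 the ether oxygen is equatorial (β) and C11 is axial (α, anti to the C4 methyl); the C11 hydroxyl lies on the C9 side of the dihydrofuran ring.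

Fragile sites are the tertiary allylic C10–O bond to a vinylogous-acid oxygen (ionisation), the doubly activated C11 carbinol (dehydration, epimerisation), the δ-lactone and pyranone (hard nucleophiles, hydride), the isopropenyl group (acid) and the pyridine nitrogen (metal binding). The real difficulty is the crowded C10–C4–C5–C6 array: two quaternary carbons flank the C5 methine, and C10 must carry its oxygen on the more hindered side next to a carbinol of defined configuration.

The key step exploits the C4/C5 pair of ring B. A quaternary C4 (methyl and C10) next to a C5 methine whose C7 chain is trans to C10 is what an (E)-2-methyl-2-enal leaves behind in a [4+2] cycloaddition. C6, flanked by an oxygenated C1 and bearing C15, maps onto the ester-bearing terminus of a 2-silyloxy diene, which after cycloaddition is a β-keto ester ready for quaternisation.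

## Logic of the disconnections

**37 ⇒ 32 + 36.** The C11–C3' bond and the C10–O–C4' ether bond are cut together. C3' of 36 is a carbon nucleophile and C4' an addition–elimination site, while 32 offers an aldehyde at C11 and a hydroxyl on C10. This removes the whole heteroaromatic in one piece and reduces the spiro problem to one tertiary carbinol. The forward step must add C3' to the aldehyde, close O–C4' without ionising C10, and place the C11 hydroxyl on the C9 side.

**36 ⇒ 35 ⇒ 33 + 34.** The lactone C–O bond and the C5'–C6' bond are cut (lactonisation, Claisen acylation). Both fragments are commodity esters. The forward acylation must occur at the terminal carbon of 33, which its dianion ensures.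

**32 ⇒ 31 ⇒ 29 ⇒ 28.** After adjusting C11 from aldehyde to alcohol to epoxide methylene, the C10–C11 bond is cut. One-carbon addition to the C10 ketone sets the spiro centre under steric control by the axial C4 methyl and keeps the carbonyl oxygen as the future ether oxygen. 28 has no stereocentre on ring C. The nucleophile must prefer the hindered enone carbonyl over the lactone and attack the α face, and the C10–O bond must not be broken afterwards.

**28 ⇒ 27 ⇒ 26 ⇒ 25 ⇒ 24.** The C8=C9 bond is cut (aldol condensation), which opens ring C to an ethyl ketone at C10 and an aldehyde at C8, both stored as silyl-protected alcohols. The forward step needs a single enolisable position on the ketone (C9; C4 is quaternary) and conditions that spare the lactone.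

**24 ⇒ 23 ⇒ 22 ⇒ 21.** The lactone is unravelled to a 1,5-diol and further to two esters. This avoids differentiating the esters by reduction. The forward oxidation must pick the unhindered C14 alcohol over the neopentyl C15 alcohol.

**21 ⇒ 20 ⇒ 19 ⇒ 18 ⇒ 17 ⇒ 16.** C16=C17 (methylenation), the C1–H bond (hydrogenation) and C1–C16 (cross-coupling of an enol triflate) are cut in turn, returning C1 to a ketone. The demand is that hydrogen, or equilibration, places the acetyl group equatorial (β), and that no other alkene or carbonyl is present at that stage; hence ring C is closed later.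

**16 ⇒ 15 ⇒ 14.** The C9–C10 bond is cut (ethyl addition to the C10 aldehyde) and the carbinol protection removed. The forward addition must prefer the aldehyde over the α-quaternary C1 ketone and two hindered esters.

**14 ⇒ 12 + 13.** The C6–C12 bond is cut (Michael addition), leaving a β-keto ester. The acrylate must enter anti to the C7 chain and the C4 methyl.

**12 ⇒ 11 ⇒ 5 + 10.** C3–C4 and C5–C6 are cut, opening ring B into an enal and a silyloxy dienoate. Two acyclic pieces then supply every carbon of ring B, the angular methyl, C10, C15 and the C7–C8 chain. The forward step must control regiochemistry, enal geometry transfer and absolute facial selectivity.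

**5 ⇒ 3 + 4, 3 ⇒ 2 ⇒ 1; 10 ⇒ 9 ⇒ 8 ⇒ 6 + 7.** The enal C=C is cut (Wittig) and the aldehyde traced to a mono-protected diol. The diene is traced through the vinyl ketone β-keto ester to an acetate aldol with acrolein. The demands are (E)-selectivity in the olefination and (Z)-selective silylation of the labile vinyl ketone.

## Other disconnections considered

**Alternative 1:** The cut is C14–C16, reconnecting lactone carbonyl and isopropenyl carbon into ring A of a tricyclic 15-hydroxy-14-ketone A1. In the forward step A1 closes to its bridged hemiketal A2. The hypoiodite of A2 (PhI(OAc)2, I2, light) gives an alkoxy radical whose β-scission breaks C14–C16, and Cu(OAc)2 oxidises the tertiary C16 radical to the isopropenyl group. The product A3 is the same compound as 28.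
- In favour: one operation makes the lactone (with unambiguous regiochemistry) and the isopropenyl group, and C1 is inherited from a trans ring fusion. On this count it is better than the chosen plan, which spends steps 11–16 on the same two groups.
- Against: A1 needs a third ring, a gem-dimethyl carbon and an oxidised angular carbon on quaternary C6, all of which are then partly destroyed. A2 is a strained 2-oxabicyclo[2.2.2]octane and may be a minor equilibrium form. The open-chain C15 alkoxy radical can lose formaldehyde, and elimination may also give the isopropylidene isomer.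
- Comparison: both routes meet at the same enone, so the end game is equal. The chosen plan never builds ring A and sets C4/C5 by catalysis. The alternative shifts cost to making A1 and relies on a radical step that is less predictable than ionic chemistry.

**Alternative 2:** The cut is C4–C5 and C2–C3, with ring C formed by the tether: triene A4 cyclises (heat or Me2AlCl) to the octalone silyl enol ether A5. A5 is written here with a six-membered ring B (two methylenes, C2 and C3, between C1 and C4), as the bond count of the cycloaddition requires; a third methylene would make a cycloheptene that does not map onto the target.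
- In favour: two rings and the quaternary C4 form in one step, and C10 is already a ring ketone. Here the alternative is better than the chosen plan, which needs ethyl addition, protection, oxidation and aldol condensation for ring C. The tethered isopropenyl ketone is also a more dependable dienophile than an intermolecular trisubstituted enal.
- Against: absolute control rests on one methyl-bearing centre (C9) next to the tether ketone, which is epimerisable and is later erased on introducing C8=C9. The cis/trans fusion of such decatrienones depends on conditions. C6 arrives unsubstituted, so both C15 and C12 must be installed at a neopentyl position, whereas the chosen diene brings C15 with it.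
- Comparison: catalyst control versus relay from a sacrificial centre. The step count is roughly equal once the linear assembly of A4 and the two C6 alkylations are counted.

**Alternative 3:** The cut is C9–C10, with C11–O traced to a C11–B bond. The alkenyl iodide A6, carrying the intact furopyranone on C4, undergoes oxidative addition to zerovalent palladium (from Pd(OAc)2 and a phosphine), 6-exo insertion into the furan C10=C11 bond and capture by B2pin2 to give boronate A7; oxidation then gives 37.
- In favour: it is the most convergent option. Ring C, the spiro centre and the C11 heteroatom arise together, and syn carbopalladation places boron (hence oxygen) on C11 cis to C9 stereospecifically. This is better than the chosen annulation, where that relationship rests on a facial preference. It would also replace the four-step C10/C11 end game by two steps.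
- Against: dearomative Heck–borylation of an electron-poor furopyranone by an alkenyl iodide, forming a spiro quaternary centre next to quaternary C4, has no close model. Direct borylation of C9–I and binding of palladium by the pyridine are likely competitors. The face of the furan attacked (C10 configuration) is not obviously controlled.
- Comparison: ring B, the lactone and the isopropenyl group would be made as in the chosen plan, so the gain is confined to the end. The chosen plan also ends with an untested step, but with a classical fallback from the same intermediate.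

Key step: step 7

Assumption: the (S)-configured catalyst is taken to expose the Cα-Re face of 5, as it does for 2-substituted acroleins; if the first analysis showed the antipode, the (R)-catalyst would be used with nothing else changed.

Assumption: 11 forms as a mixture at C6, which is of no consequence because C6 is planar in 12.

Abbreviations: TBS = tert-butyldimethylsilyl; TBDPS = tert-butyldiphenylsilyl.

## Steps

Step 1
Reactants: 1 propane-1,3-diol
Product: 2 3-(tert-butyldiphenylsilyloxy)propan-1-ol
Conditions: NaH (1.0 equiv), THF, 0 → 23 °C; then tBuPh2SiCl (1.0 equiv)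
Reagents that add atoms: tert-butyl(chloro)diphenylsilane, CC(C)(C)[Si](Cl)(c1ccccc1)c1ccccc1
Why: O-silylation of the sparingly soluble mono-sodium alkoxide of a symmetrical diol should stop at the mono-ether; the TBDPS group is chosen over a more labile silyl ether because it must survive the hydrolysis of two enol ethers (steps 7 and 12) and the Lewis acid of step 7.

Step 2
Reactants: 2 3-(tert-butyldiphenylsilyloxy)propan-1-ol
Product: 3 3-(tert-butyldiphenylsilyloxy)propanal
Conditions: 2,2,6,6-tetramethylpiperidin-1-oxyl (10 mol %), PhI(OAc)2, CH2Cl2, 23 °C
Reagents that add atoms: none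
Why: Oxoammonium-mediated oxidation of a primary alcohol stops at the aldehyde and is neutral enough to avoid β-elimination of the silyloxy group.

Step 3
Reactants: 3 3-(tert-butyldiphenylsilyloxy)propanal; 4 2-(triphenylphosphoranylidene)propanal
Product: 5 (E)-5-(tert-butyldiphenylsilyloxy)-2-methylpent-2-enal
Conditions: PhMe, 90 °C
Reagents that add atoms: none
Why: Wittig olefination with a stabilised formyl ylide should give the (E)-enal (formyl trans to the chain), the geometry that becomes the trans C10/C7 relationship of ring B.

Step 4
Reactants: 6 methyl acetate; 7 acrolein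
Product: 8 methyl 3-hydroxypent-4-enoate (racemic)
Conditions: LiN(iPr)2, THF, −78 °C; then 7, −78 °C
Reagents that add atoms: none
Why: Aldol addition of a lithium ester enolate to an enal occurs 1,2 at low temperature; the carbinol centre is oxidised in the next step, so no stereocontrol is needed.

Step 5
Reactants: 8 methyl 3-hydroxypent-4-enoate
Product: 9 methyl 3-oxopent-4-enoate
Conditions: Dess–Martin periodinane, CH2Cl2, 0 °C; crude used at once
Reagents that add atoms: none
Why: Periodinane oxidation of the allylic alcohol under non-basic conditions gives the vinyl ketone β-keto ester, which polymerises readily and is therefore silylated directly.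

Step 6
Reactants: 9 methyl 3-oxopent-4-enoate
Product: 10 methyl (Z)-3-(tert-butyldimethylsilyloxy)penta-2,4-dienoate
Conditions: tBuMe2SiOTf, Et3N, Et2O, −78 → 0 °C
Reagents that add atoms: tert-butyldimethylsilyl triflate, CC(C)(C)[Si](C)(C)OS(=O)(=O)C(F)(F)F
Why: Soft enolisation and O-silylation of the β-keto ester trap the hydrogen-bonded cis-enol and should give mainly the (Z)-silyl dienol ether, whose ester points outward in the s-cis diene; any (E)-isomer is a poorer diene and should remain unreacted in step 7.

Step 7
Reactants: 5 (E)-5-(tert-butyldiphenylsilyloxy)-2-methylpent-2-enal; 10 methyl (Z)-3-(tert-butyldimethylsilyloxy)penta-2,4-dienoate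
Product: 12 ring-B aldehyde β-keto ester (enol form): methyl (5R,6S)-5-formyl-2-hydroxy-5-methyl-6-[2-(tert-butyldiphenylsilyloxy)ethyl]cyclohex-1-ene-1-carboxylate, via silyl enol ether cycloadduct 11 (not isolated)
Conditions: (S)-tetrahydro-1-(2-methylphenyl)-3,3-diphenyl-1H,3H-pyrrolo[1,2-c][1,3,2]oxazaborole·HN(SO2CF3)2 (20 mol %), CH2Cl2, −78 → −40 °C; then 1 M HCl, THF, 0 °C
Reagents that add atoms: none
Why: The cationic boron Lewis acid binds the formyl oxygen of 5 (s-trans enal) and lowers its LUMO enough for the push–pull diene 10 to react at low temperature; the closest known reaction type is the oxazaborolidinium-catalysed Diels–Alder reaction of 2-substituted enals with 2-silyloxy-1,3-dienes. Ring B closes by [4+2] cycloaddition in which C6 (the enol-ether β-carbon of 10) bonds to the enal β-carbon C5 and the vinyl terminus C3 to the α-carbon C4, either concertedly but asynchronously or as a Mukaiyama–Michael addition followed by Michael-type closure of the boron enolate onto the silyloxocarbenium-activated vinyl ketone (the second event is a conjugate addition, not an aldol); both paths end at 11. Regiochemistry follows the silyloxy group, which makes C6 the nucleophilic terminus despite its ester. The C4/C5 relative configuration (C10 trans to the C7 chain, methyl cis to it) is the suprafacial transcription of the (E)-geometry of 5, and a stepwise path keeps it only if ring closure outruns C4–C5 rotation, which the tethered cation should ensure. The absolute configuration at C4, and with it C5, comes from the catalyst: the phenyl group cis to the bound aldehyde shields one face so that the diene adds to the Cα-Re face. C6 forms as a mixture and is erased when the acid work-up cleaves the silyl enol ether to the enolised β-keto ester 12. The step therefore needs regio- and π-facial selectivity and retention of the enal geometry; the outward ester of (Z)-10 keeps the s-cis conformer accessible, and the TBDPS ether is inert to the Lewis acid and to the dilute acid.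

Step 8
Reactants: 12 ring-B aldehyde β-keto ester; 13 tert-butyl acrylate
Product: 14 C6-quaternary keto aldehyde diester (C1 ketone; C6 bears CO2Me on the β face and CH2CH2CO2tBu on the α face; C4 and C5 as in 12)
Conditions: Cs2CO3 (20 mol %), MeCN, 0 → 23 °C
Reagents that add atoms: none
Why: Base-catalysed Michael addition of the β-keto ester makes C6 quaternary; the acrylate should approach the enolate on the α face, anti to the adjacent C7 chain (pushed pseudo-axial by A(1,2) strain with the ester) and to the C4 methyl, so that C12 ends α and C15 β; the aldehyde has no α-hydrogen and tolerates the mild base.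

Step 9
Reactants: 14 C6-quaternary keto aldehyde diester
Product: 15 C10 ethyl carbinol (secondary alcohol at C10 as an epimer mixture; otherwise as 14)
Conditions: EtMgBr (1.2 equiv), Et2O/THF, −78 °C
Reagents that add atoms: ethylmagnesium bromide, CC[Mg]Br
Why: Grignard addition should be much faster to the aldehyde than to the α-quaternary C1 ketone or the hindered methyl and tert-butyl esters at −78 °C; C10 is oxidised later, so its configuration is irrelevant.

Step 10
Reactants: 15 C10 ethyl carbinol
Product: 16 C10 TBS ether of 15
Conditions: tBuMe2SiOTf, 2,6-lutidine, CH2Cl2, −78 → 0 °C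
Reagents that add atoms: tert-butyldimethylsilyl triflate, CC(C)(C)[Si](C)(C)OS(=O)(=O)C(F)(F)F
Why: Silyl triflate protection of the hindered secondary alcohol masks C10 during the enolate and palladium chemistry at C1; both silyl ethers come off together in step 17, so the protection costs one step.

Step 11
Reactants: 16 C10 TBS ether
Product: 17 C1 enol triflate (C1=C2; trifluoromethanesulfonyloxy on C1)
Conditions: KN(SiMe3)2, THF, −78 °C; then PhN(SO2CF3)2, −78 → 0 °C
Reagents that add atoms: N-phenylbis(trifluoromethanesulfonimide), O=S(=O)(N(c1ccccc1)S(=O)(=O)C(F)(F)F)C(F)(F)F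
Why: The C1 ketone can enolise only toward C2 (C6 is quaternary) and is more acidic than the ester α-positions, so kinetic deprotonation and O-triflation should give a single enol triflate.

Step 12
Reactants: 17 C1 enol triflate
Product: 19 C1-acetyl cyclohexene (conjugated methyl ketone; C1=C2), via ethoxydiene 18 (not isolated)
Conditions: CH2=C(OEt)SnBu3, Pd(PPh3)4 (5 mol %), LiCl, THF, 65 °C; then 1 M HCl, THF, 0 °C
Reagents that add atoms: tributyl(1-ethoxyvinyl)stannane, CCCC[Sn](CCCC)(CCCC)C(=C)OCC; water, O
Why: Stille coupling of the alkenyl triflate with an acetyl-anion equivalent, then hydrolysis of the very labile 2-ethoxydiene, installs C16 as an acetyl group; the brief dilute acid leaves the TBDPS ether, the hindered TBS ether and the tert-butyl ester intact.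

Step 13
Reactants: 19 C1-acetyl cyclohexene
Product: 20 saturated methyl ketone (C1: acetyl β and equatorial; H α)
Conditions: H2 (1 atm), 10% Pd/C, EtOAc, 23 °C
Reagents that add atoms: none
Why: Catalytic hydrogenation of the conjugated C1=C2 bond should deliver hydrogen to the α face, away from the axial C15 ester and C4 methyl, setting C1 with the acetyl group equatorial; this is also the more stable epimer, so epimerisation α to the ketone converges on it, and no other reducible group is present.

Step 14
Reactants: 20 saturated methyl ketone
Product: 21 C1-isopropenyl diester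
Conditions: Ph3PCH3Br, KOtBu, THF, 0 → 50 °C
Reagents that add atoms: methyltriphenylphosphonium bromide, C[P+](c1ccccc1)(c1ccccc1)c1ccccc1.[Br-]
Why: Wittig methylenation of the methyl ketone gives the isopropenyl group; the ylide does not attack the esters, and the only epimerisable centre (C1) already has its stable configuration.

Step 15
Reactants: 21 C1-isopropenyl diester
Product: 22 1,5-diol (C14 and C15 primary alcohols)
Conditions: LiAlH4, THF, 0 → 65 °C
Reagents that add atoms: none
Why: Hydride reduction of both esters (no other reducible group is present) turns the ester differentiation into a steric problem that the next step solves.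

Step 16
Reactants: 22 1,5-diol
Product: 24 spiro δ-lactone (C14 carbonyl; ring oxygen on C15), via lactol 23 (not isolated)
Conditions: 2,2,6,6-tetramethylpiperidin-1-oxyl (20 mol %), PhI(OAc)2 (2.5 equiv), CH2Cl2, 23 °C
Reagents that add atoms: none
Why: Oxidative lactonisation of a 1,5-diol: the oxoammonium oxidant should take the unhindered C14 alcohol far faster than the neopentyl, axial C15 alcohol; the C14 aldehyde is trapped by the C15 hydroxyl as a lactol and oxidised on, which places the carbonyl at C14 as in the target.

Step 17
Reactants: 24 spiro δ-lactone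
Product: 25 lactone diol (C8 primary and C10 secondary alcohols)
Conditions: HF·pyridine, pyridine, THF, 0 → 40 °C
Reagents that add atoms: none
Why: Buffered fluoride cleaves both silyl ethers and leaves the lactone and the isopropenyl group untouched.

Step 18
Reactants: 25 lactone diol
Product: 26 keto aldehyde (C10 ethyl ketone; C8 aldehyde)
Conditions: Dess–Martin periodinane (3 equiv), CH2Cl2, 23 °C
Reagents that add atoms: none
Why: Periodinane oxidises the primary and the hindered secondary alcohol in one operation to the 1,5-keto aldehyde without epimerising C5, which is not α to either carbonyl.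

Step 19
Reactants: 26 keto aldehyde
Product: 28 seco-lactone enone (rings B and C; C10 ketone; C8=C9), via β-hydroxy ketone 27 (not isolated)
Conditions: Bn2NH·CF3CO2H (20 mol %), PhH, 60 °C
Reagents that add atoms: none
Why: Intramolecular aldol condensation: the ethyl ketone can enolise only toward C9, C9 adds to the C8 aldehyde in a six-membered closure, and loss of water gives the conjugated enone; the trans ring fusion is already fixed by C4 and C5, and the weakly acidic ammonium salt spares the lactone.

Step 20
Reactants: 28 seco-lactone enone
Product: 29 spiro epoxide (C11 methylene α and axial; epoxide oxygen β on C10)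
Conditions: Me3SI, KN(SiMe3)2, THF, −10 → 0 °C
Reagents that add atoms: trimethylsulfonium iodide, C[S+](C)C.[I-]
Why: Corey–Chaykovsky epoxidation: the sulfonium ylide adds 1,2 to the enone carbonyl and should approach C10 axially on the α face, anti to the axial C4 methyl, so that C11 is α and the oxygen β as in the target; the ylide should not open the lactone at this temperature.

Step 21
Reactants: 29 spiro epoxide
Product: 31 diol lactone (tertiary C10 hydroxyl β; primary C11 hydroxyl), via potassium hydroxy carboxylate 30 (not isolated)
Conditions: KOH, DMSO/H2O, 80 °C; then 1 M HCl to pH 3, 23 °C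
Reagents that add atoms: potassium hydroxide, [K+].[OH-]
Why: Hydroxide opens the epoxide by SN2 attack at the primary carbon C11, so the C10–O bond and its configuration are untouched; the lactone is saponified under these conditions and should re-close on mild acidification.

Step 22
Reactants: 31 diol lactone
Product: 32 α-hydroxy aldehyde (C11 formyl on C10; tertiary hydroxyl retained)
Conditions: SO3·pyridine, DMSO, iPr2NEt, CH2Cl2, 0 °C
Reagents that add atoms: none
Why: Parikh–Doering oxidation converts the primary alcohol to the aldehyde without touching the tertiary allylic alcohol and without the glycol cleavage that iodine-based oxidants can cause; 32 is used without delay.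

Step 23
Reactants: 33 methyl acetoacetate; 34 methyl nicotinate
Product: 35 methyl 3,5-dioxo-5-(pyridin-3-yl)pentanoate
Conditions: LiN(iPr)2 (2.2 equiv), THF, −78 → 0 °C; then 34
Reagents that add atoms: none
Why: Claisen acylation of the acetoacetate dianion occurs at its terminal carbon, the more reactive site.

Step 24
Reactants: 35 methyl 3,5-dioxo-5-(pyridin-3-yl)pentanoate
Product: 36 4-hydroxy-6-(pyridin-3-yl)-2H-pyran-2-one
Conditions: 1,8-diazabicyclo[5.4.0]undec-7-ene (20 mol %), PhMe, 110 °C
Reagents that add atoms: none
Why: The enol oxygen at C5 of the triketide attacks the ester and expels methanol, giving the 4-hydroxy-2-pyranone.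

Step 25
Reactants: 32 α-hydroxy aldehyde; 36 4-hydroxy-6-(pyridin-3-yl)-2H-pyran-2-one
Product: 37 target
Conditions: [H3NCH2CH2NH3](OAc)2 (20 mol %), MeCN/EtOH, 23 → 45 °C
Reagents that add atoms: none
Why: Proposed new method: C3' of 36 should add to the aldehyde (Knoevenagel-type), and the tertiary C10 hydroxyl should then add to C4' and lose water (5-exo addition–elimination) to form the dihydrofuran; aromatisation is blocked because C10 has no hydrogen, so the sequence should stop at the hydroxy-dihydrofuran, with the C11 hydroxyl entering (or equilibrating through the alkylidene/oxocarbenium form) on the less hindered C9 side while C10 keeps the configuration set in step 20; the closest known reaction types are the interrupted Feist–Bénary reaction and the condensation of 1,3-dicarbonyl compounds with α-hydroxy aldehydes to furans (García González reaction).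

## Compound list

1 | propane-1,3-diol | OCCCO | starting material
2 | 3-(tert-butyldiphenylsilyloxy)propan-1-ol | OCCCO[Si](c1ccccc1)(c1ccccc1)C(C)(C)C | intermediate
3 | 3-(tert-butyldiphenylsilyloxy)propanal | O=CCCO[Si](c1ccccc1)(c1ccccc1)C(C)(C)C | intermediate
4 | 2-(triphenylphosphoranylidene)propanal | CC(C=O)=P(c1ccccc1)(c1ccccc1)c1ccccc1 | starting material
5 | (E)-5-(tert-butyldiphenylsilyloxy)-2-methylpent-2-enal | O=C/C(C)=C/CCO[Si](c1ccccc1)(c1ccccc1)C(C)(C)C | intermediate
6 | methyl acetate | COC(C)=O | starting material
7 | acrolein | C=CC=O | starting material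
8 | methyl 3-hydroxypent-4-enoate (racemic) | COC(=O)CC(O)C=C | intermediate
9 | methyl 3-oxopent-4-enoate | COC(=O)CC(=O)C=C | intermediate
10 | methyl (Z)-3-(tert-butyldimethylsilyloxy)penta-2,4-dienoate | C=C/C(O[Si](C)(C)C(C)(C)C)=C/C(=O)OC | intermediate
11 | silyl enol ether cycloadduct (C6 mixture) | COC(=O)C1C(O[Si](C)(C)C(C)(C)C)=CC[C@@](C)(C=O)[C@@H]1CCO[Si](c1ccccc1)(c1ccccc1)C(C)(C)C | intermediate
12 | ring-B aldehyde β-keto ester, enol form (5R,6S) | COC(=O)C1=C(O)CC[C@@](C)(C=O)[C@@H]1CCO[Si](c1ccccc1)(c1ccccc1)C(C)(C)C | intermediate
13 | tert-butyl acrylate | C=CC(=O)OC(C)(C)C | starting material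
14 | C6-quaternary keto aldehyde diester | O=C1CC[C@@](C)(C=O)[C@H](CCO[Si](c2ccccc2)(c2ccccc2)C(C)(C)C)[C@@]1(C(=O)OC)CCC(=O)OC(C)(C)C | intermediate
15 | C10 ethyl carbinol (C10 epimers) | O=C1CC[C@@](C)(C(O)CC)[C@H](CCO[Si](c2ccccc2)(c2ccccc2)C(C)(C)C)[C@@]1(C(=O)OC)CCC(=O)OC(C)(C)C | intermediate
16 | C10 TBS ether (C10 epimers) | O=C1CC[C@@](C)(C(CC)O[Si](C)(C)C(C)(C)C)[C@H](CCO[Si](c2ccccc2)(c2ccccc2)C(C)(C)C)[C@@]1(C(=O)OC)CCC(=O)OC(C)(C)C | intermediate
17 | C1 enol triflate | O=S(=O)(OC1=CC[C@@](C)(C(CC)O[Si](C)(C)C(C)(C)C)[C@H](CCO[Si](c2ccccc2)(c2ccccc2)C(C)(C)C)[C@@]1(C(=O)OC)CCC(=O)OC(C)(C)C)C(F)(F)F | intermediate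
18 | ethoxydiene | C=C(OCC)C1=CC[C@@](C)(C(CC)O[Si](C)(C)C(C)(C)C)[C@H](CCO[Si](c2ccccc2)(c2ccccc2)C(C)(C)C)[C@@]1(C(=O)OC)CCC(=O)OC(C)(C)C | intermediate
19 | C1-acetyl cyclohexene | CC(=O)C1=CC[C@@](C)(C(CC)O[Si](C)(C)C(C)(C)C)[C@H](CCO[Si](c2ccccc2)(c2ccccc2)C(C)(C)C)[C@@]1(C(=O)OC)CCC(=O)OC(C)(C)C | intermediate
20 | saturated methyl ketone (acetyl β at C1) | CC(=O)[C@@H]1CC[C@@](C)(C(CC)O[Si](C)(C)C(C)(C)C)[C@H](CCO[Si](c2ccccc2)(c2ccccc2)C(C)(C)C)[C@@]1(C(=O)OC)CCC(=O)OC(C)(C)C | intermediate
21 | C1-isopropenyl diester | C=C(C)[C@@H]1CC[C@@](C)(C(CC)O[Si](C)(C)C(C)(C)C)[C@H](CCO[Si](c2ccccc2)(c2ccccc2)C(C)(C)C)[C@@]1(C(=O)OC)CCC(=O)OC(C)(C)C | intermediate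
22 | 1,5-diol | C=C(C)[C@@H]1CC[C@@](C)(C(CC)O[Si](C)(C)C(C)(C)C)[C@H](CCO[Si](c2ccccc2)(c2ccccc2)C(C)(C)C)[C@@]1(CO)CCCO | intermediate
23 | lactol (C14 epimers) | C=C(C)[C@@H]1CC[C@@](C)(C(CC)O[Si](C)(C)C(C)(C)C)[C@H](CCO[Si](c2ccccc2)(c2ccccc2)C(C)(C)C)[C@@]12CCC(O)OC2 | intermediate
24 | spiro δ-lactone, bis-silyl ether | C=C(C)[C@@H]1CC[C@@](C)(C(CC)O[Si](C)(C)C(C)(C)C)[C@H](CCO[Si](c2ccccc2)(c2ccccc2)C(C)(C)C)[C@@]12CCC(=O)OC2 | intermediate
25 | lactone diol | C=C(C)[C@@H]1CC[C@@](C)(C(O)CC)[C@H](CCO)[C@@]12CCC(=O)OC2 | intermediate
26 | keto aldehyde | C=C(C)[C@@H]1CC[C@@](C)(C(=O)CC)[C@H](CC=O)[C@@]12CCC(=O)OC2 | intermediate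
27 | β-hydroxy ketone (aldol; C8 and C9 mixtures) | C=C(C)[C@@H]1CC[C@]2(C)[C@H](CC(O)C(C)C2=O)[C@@]12CCC(=O)OC2 | intermediate
28 | seco-lactone enone | C=C(C)[C@@H]1CC[C@]2(C)[C@H](CC=C(C)C2=O)[C@@]12CCC(=O)OC2 | intermediate
29 | spiro epoxide | C=C(C)[C@@H]1CC[C@]2(C)[C@H](CC=C(C)[C@]23CO3)[C@@]12CCC(=O)OC2 | intermediate
30 | potassium hydroxy carboxylate (opened lactone triol) | C=C(C)[C@@H]1CC[C@]2(C)[C@H](CC=C(C)[C@]2(O)CO)[C@@]1(CO)CCC(=O)[O-].[K+] | intermediate
31 | diol lactone | C=C(C)[C@@H]1CC[C@]2(C)[C@H](CC=C(C)[C@]2(O)CO)[C@@]12CCC(=O)OC2 | intermediate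
32 | α-hydroxy aldehyde | C=C(C)[C@@H]1CC[C@]2(C)[C@H](CC=C(C)[C@]2(O)C=O)[C@@]12CCC(=O)OC2 | intermediate
33 | methyl acetoacetate | CC(=O)CC(=O)OC | starting material
34 | methyl nicotinate | COC(=O)c1cccnc1 | starting material
35 | methyl 3,5-dioxo-5-(pyridin-3-yl)pentanoate | COC(=O)CC(=O)CC(=O)c1cccnc1 | intermediate
36 | 4-hydroxy-6-(pyridin-3-yl)-2H-pyran-2-one | O=c1cc(O)cc(-c2cccnc2)o1 | intermediate
37 | CNP0126103.3 | C=C(C)[C@@H]1CC[C@]2(C)[C@H](CC=C(C)[C@@]23Oc2cc(-c4cccnc4)oc(=O)c2[C@@H]3O)[C@@]12CCC(=O)OC2 | target

## Step count and least certain steps

Total step count: 25. Longest linear sequence: 20 steps (steps 1–3, 7–22 and 25).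

**Step 25 (bears the label).** Most likely failures are interception of the Knoevenagel-type intermediate by a second molecule of 36, α-ketol rearrangement of 32 under amine catalysis, or ring closure before the C11 configuration has settled on the C9 side. The fallback uses known reaction types and sets out from 32:
- Chlorite oxidation (NaClO2, NaH2PO4, 2-methylbut-2-ene) should give the α-hydroxy acid F1.
- Carbodiimide coupling of F1 with 36 (N,N'-dicyclohexylcarbodiimide, 4-(dimethylamino)pyridine), with O-to-C acyl shift, should give the 3-acyl-4-hydroxypyranone F2.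
- Acid-catalysed cyclodehydration (p-toluenesulfonic acid, PhMe) should give the spiro furanone F3; ionisation at C10 is disfavoured there by the adjacent carbonyl.
- Reduction with NaBH4/CeCl3 is expected to deliver hydride from the C9 side and so give mainly the 11-epi alcohol F4.
- F4 would be equilibrated in mildly acidic aqueous THF through the C11 cation, which water should capture from the C9 side, returning to the route at 37.

**Step 7 (key step).** The ester lowers the nucleophilicity of the diene terminus, so the cycloaddition may be slow. Silyl transfer from a stepwise intermediate to the triflimide could start an achiral silyl-Lewis-acid pathway and erode the enantioselectivity, and a stepwise path could also lose the enal geometry. The fallback sets out from 5 and 10: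
- EtAlCl2-promoted cycloaddition (CH2Cl2, −78 °C) and the same acidic work-up would give 11 with its enantiomer F5, and then 12 with its enantiomer F6.
- Condensation of the aldehydes with (1R,2R)-N,N'-dimethyl-1,2-diphenylethane-1,2-diamine would give the diastereomeric aminals F7 (from 12) and F8 (from F6), to be separated by chromatography.
- Dilute-acid hydrolysis of F7 returns to the route at 12.

**Step 9.** Competing addition to, or enolisation of, the C1 ketone, or β-hydride reduction of the neopentyl aldehyde, would lower chemoselectivity. The fallback sets out from 12 and changes the order: two equivalents of EtMgBr (the first forms the magnesium enolate of the β-keto ester, which shields C1 and the ester) should give the carbinol β-keto ester F9; silylation of the carbinol (tBuMe2SiCl, imidazole, DMF) gives the TBS ether F10; Michael addition of F10 to 13 under the conditions of step 8 returns to the route at 16.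

**Step 20.** Methylene transfer to the hindered, conjugated C10 carbonyl may be incomplete, and the basic ylide may instead deprotonate at C7 or attack the lactone. The fallback sets out from 28: chloromethyllithium generated in its presence (ICH2Cl, MeLi·LiBr, THF, −78 °C) should add to the ketone from the same α face to give the chlorohydrin F11 (as its alkoxide), which closes on warming and returns to the route at 29.

**Step 21.** SN2 attack of hydroxide at the neopentyl-like C11 may be slow, allowing SN2' opening at C8, ionisation at C10 or incomplete relactonisation. The fallback sets out from 29: sodium thiophenolate should open the epoxide at C11 to the β-hydroxy sulfide F12; NaIO4 oxidation gives the sulfoxide F13; Pummerer rearrangement ((CF3CO)2O, 2,6-lutidine, then aqueous NaHCO3) unmasks the aldehyde and returns to the route at 32, bypassing 31.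

## Further compounds

F1 | step 25 | α-hydroxy acid | C=C(C)[C@@H]1CC[C@]2(C)[C@H](CC=C(C)[C@]2(O)C(=O)O)[C@@]12CCC(=O)OC2
F2 | step 25 | 3-acyl-4-hydroxypyranone | C=C(C)[C@@H]1CC[C@]2(C)[C@H](CC=C(C)[C@]2(O)C(=O)c2c(O)cc(-c3cccnc3)oc2=O)[C@@]12CCC(=O)OC2
F3 | step 25 | spiro furanone (C11 ketone) | C=C(C)[C@@H]1CC[C@]2(C)[C@H](CC=C(C)[C@@]23Oc2cc(-c4cccnc4)oc(=O)c2C3=O)[C@@]12CCC(=O)OC2
F4 | step 25 | 11-epi alcohol | C=C(C)[C@@H]1CC[C@]2(C)[C@H](CC=C(C)[C@@]23Oc2cc(-c4cccnc4)oc(=O)c2[C@H]3O)[C@@]12CCC(=O)OC2
F5 | step 7 | enantiomer of 11 | COC(=O)C1C(O[Si](C)(C)C(C)(C)C)=CC[C@](C)(C=O)[C@H]1CCO[Si](c1ccccc1)(c1ccccc1)C(C)(C)C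
F6 | step 7 | enantiomer of 12 | COC(=O)C1=C(O)CC[C@](C)(C=O)[C@H]1CCO[Si](c1ccccc1)(c1ccccc1)C(C)(C)C
F7 | step 7 | aminal of 12 with the (R,R)-diamine | COC(=O)C1=C(O)CC[C@@](C)(C2N(C)[C@H](c3ccccc3)[C@@H](c3ccccc3)N2C)[C@@H]1CCO[Si](c1ccccc1)(c1ccccc1)C(C)(C)C
F8 | step 7 | aminal of F6 with the (R,R)-diamine | COC(=O)C1=C(O)CC[C@](C)(C2N(C)[C@H](c3ccccc3)[C@@H](c3ccccc3)N2C)[C@H]1CCO[Si](c1ccccc1)(c1ccccc1)C(C)(C)C
F9 | step 9 | carbinol β-keto ester (C10 epimers) | COC(=O)C1=C(O)CC[C@@](C)(C(O)CC)[C@@H]1CCO[Si](c1ccccc1)(c1ccccc1)C(C)(C)C
F10 | step 9 | TBS ether of F9 | COC(=O)C1=C(O)CC[C@@](C)(C(CC)O[Si](C)(C)C(C)(C)C)[C@@H]1CCO[Si](c1ccccc1)(c1ccccc1)C(C)(C)C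
F11 | step 20 | chlorohydrin | C=C(C)[C@@H]1CC[C@]2(C)[C@H](CC=C(C)[C@]2(O)CCl)[C@@]12CCC(=O)OC2
F12 | step 21 | β-hydroxy sulfide | C=C(C)[C@@H]1CC[C@]2(C)[C@H](CC=C(C)[C@]2(O)CSc2ccccc2)[C@@]12CCC(=O)OC2
F13 | step 21 | β-hydroxy sulfoxide (sulfur epimers) | C=C(C)[C@@H]1CC[C@]2(C)[C@H](CC=C(C)[C@]2(O)CS(=O)c2ccccc2)[C@@]12CCC(=O)OC2
A1 | alternative 1 | tricyclic 15-hydroxy-14-ketone | CC1(C)[C@@H]2CC[C@]3(C)[C@H](CC=C(C)C3=O)[C@@]2(CO)CCC1=O
A2 | alternative 1 | bridged hemiketal of A1 | CC1(C)[C@@H]2CC[C@]3(C)[C@H](CC=C(C)C3=O)[C@@]24CC[C@]1(O)OC4
A3 | alternative 1 | seco-lactone enone (same compound as 28) | C=C(C)[C@@H]1CC[C@]2(C)[C@H](CC=C(C)C2=O)[C@@]12CCC(=O)OC2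
A4 | alternative 2 | silyloxy triene with tethered isopropenyl ketone | C=C(O[Si](C)(C)C(C)(C)C)/C=C/CC[C@H](C)C(=O)C(C)=C
A5 | alternative 2 | trans-fused octalone silyl enol ether (six-membered ring B) | C1C[C@]2(C)[C@H](CC[C@H](C)C2=O)C=C1O[Si](C)(C)C(C)(C)C
A6 | alternative 3 | alkenyl iodide with furopyranone on C4 | C=C(C)[C@@H]1CC[C@@](C)(c2cc3c(=O)oc(-c4cccnc4)cc3o2)[C@H](C/C=C(/C)I)[C@@]12CCC(=O)OC2
A7 | alternative 3 | C11 pinacol boronate of the complete skeleton | C=C(C)[C@@H]1CC[C@]2(C)[C@H](CC=C(C)[C@@]23Oc2cc(-c4cccnc4)oc(=O)c2[C@@H]3B2OC(C)(C)C(C)(C)O2)[C@@]12CCC(=O)OC2
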